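**Retrosynthetic overview**

1. Feature: in the bicyclo[5.3.0]decane core, the methylene-bearing C1 of the seven-membered ring is attached to ring-fusion carbon C10, and C10 lies β to C8 of the five-membered ring. With C8 as a ketone (later the C7=C8 alkene) and C1 as a nitronate (masked C=O, later C=CH2), C1–C10 is a conjugate-addition bond.
2. Target ⇒ (desilylation, C1 methylenation, Nef reaction, enol triflate reduction) trans-fused nitro hydroazulenone ⇒ 7-exo-trig nitro-Michael closure of a 4,5-trans-disubstituted cyclopent-2-enone with a nitropropyl group on C4.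
3. Enone ⇒ C5–C6 Mukaiyama aldol of a C5 aldehyde with a cyclopentanone silyl enol ether, then 1,3-transposition of the carbonyl from C10 to C8. The nitro group comes from the allyl terminus (hydroboration, iodide, AgNO2).
4. Aldehyde ⇒ geraniol: asymmetric epoxidation and allyl opening at C4 set C2′ and C4, and a second asymmetric epoxidation with 5-exo closure sets C5′.
5. Ring order: oxolane (step 3), five-membered carbocycle (bought in with the hydroxycyclopentenone), seven-membered ring last (step 17).

Key step: step 17

Numbering: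
- Seven-membered ring: C1(=CH2)–C2–C3–C4–C5(OH)–C6–C10.
- Five-membered ring: C6–C7(CH3)=C8–C9–C10.
- Oxolane: O–C2′(CH3)–C3′–C4′–C5′, with C2′ on C4.
- β is the face of the five-membered ring that carries the C6–C5 bond (and the C8 oxygen of 10–20); α is the other face.

Assumption: the L-fructose-derived enantiomer of the Shi ketone is taken as a purchasable catalyst; C10 in 15–21 and C1 in 24–26 are epimer mixtures of no consequence and are written without configuration.

**Route**

Step 1
Reactants: 1 geraniol
Product: 2 (2S,3S)-2,3-epoxygeraniol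
Conditions: Ti(OiPr)4 (5 mol%), L-(+)-diethyl tartrate (6 mol%), t-BuOOH, 4 Å MS, CH2Cl2, −20 °C
Reagents that add atoms: tert-butyl hydroperoxide CC(C)(C)OO
Why: Sharpless asymmetric epoxidation touches only the allylic C4=C2′ alkene, and the L-(+)-tartrate catalyst delivers oxygen to the face that gives the (2S,3S)-epoxide, which fixes C2′ and prepares C4 for inversion.

Step 2
Reactants: 2 (2S,3S)-2,3-epoxygeraniol; 3 allylmagnesium bromide
Product: 4 allyl 1,3-diol
Conditions: 3 (4 equiv), CuI (20 mol%), Et2O/THF, −40 → 0 °C; aq. NH4Cl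
Reagents that add atoms: none
Why: Copper-catalysed SN2 opening of a trisubstituted 2,3-epoxy alcohol takes place at the less hindered secondary carbon C4 with inversion, so that the 1,3-diol should carry C4 in the R and the untouched tertiary carbinol C2′ in the S configuration, while any 1,2-diol from the other opening mode can be removed with NaIO4.

Step 3
Reactants: 4 allyl 1,3-diol
Product: 6 cis-oxolane diol, via epoxy diol 5 (not isolated)
Conditions: L-fructose-derived Shi ketone (30 mol%), KHSO5 (as 2KHSO5·KHSO4·K2SO4), K2CO3, Bu4NHSO4, MeCN/CH2(OMe)2/aq. Na2B4O7 buffer, 0 °C; then CSA (10 mol%), CH2Cl2, 0 °C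
Reagents that add atoms: potassium peroxymonosulfate [K+].[O-]S(=O)(=O)OO
Why: Shi epoxidation is reagent-controlled and prefers the electron-rich trisubstituted alkene to the terminal one, the L-fructose-derived ketone giving the (S)-epoxide at C5′, and the acid-catalysed 5-exo-tet opening by the C2′ hydroxyl group inverts that carbon and thus sets C5′ (R) with the C4 branch and the hydroxyisopropyl group cis on the oxolane.

Step 4
Reactants: 6 cis-oxolane diol
Product: 7 diacetate
Conditions: Ac2O, Et3N, DMAP, CH2Cl2, rt → 40 °C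
Reagents that add atoms: acetic anhydride CC(=O)OC(C)=O
Why: DMAP-catalysed acylation esterifies the primary hydroxyl group at once and the tertiary one on longer reaction, and no stereocentre is touched.

Step 5
Reactants: 7 diacetate
Product: 8 primary alcohol with tertiary acetate
Conditions: K2CO3 (0.2 equiv), MeOH, 0 °C
Reagents that add atoms: none
Why: Base-catalysed transesterification tells the two esters apart by steric hindrance, the primary acetate being methanolysed much faster than the tertiary one.

Step 6
Reactants: 8 primary alcohol with tertiary acetate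
Product: 9 C5 aldehyde
Conditions: DMP, NaHCO3, CH2Cl2, 0 °C → rt
Reagents that add atoms: none
Why: Dess–Martin oxidation in the presence of NaHCO3 is close to neutral, which should avoid epimerisation at C4 and retro-oxa-Michael opening of the β-alkoxy aldehyde.

Step 7
Reactants: 10 (R)-4-hydroxycyclopent-2-en-1-one
Product: 11 (R)-4-(triethylsilyloxy)cyclopent-2-en-1-one
Conditions: TESCl, imidazole, CH2Cl2, 0 °C
Reagents that add atoms: chlorotriethylsilane CC[Si](Cl)(CC)CC
Why: Silyl ether formation under standard imidazole catalysis; the triethylsilyl group is chosen because it can be removed in step 15 beside the hindered C5 TBS ether.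

Step 8
Reactants: 11 (R)-4-(triethylsilyloxy)cyclopent-2-en-1-one
Product: 12 trimethylsilyl enol ether
Conditions: MeMgBr, CuBr·SMe2 (10 mol%), TMSCl, DMPU, THF, −78 °C; Et3N, then cold aq. NaHCO3
Reagents that add atoms: methylmagnesium bromide C[Mg]Br; chlorotrimethylsilane C[Si](C)(C)Cl
Why: Copper-catalysed conjugate addition of the Grignard reagent, accelerated by TMSCl, brings the methyl group to C7 anti to the C8 silyloxy group and traps the C10 enolate regiospecifically as its silyl ether before β-elimination can set in.

Step 9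
Reactants: 9 C5 aldehyde; 12 trimethylsilyl enol ether
Product: 13 aldol adduct
Conditions: BF3·OEt2, CH2Cl2, −78 °C; aq. NaHCO3
Reagents that add atoms: none
Why: Mukaiyama aldol addition through an open transition state, in which non-chelating BF3 lets the Felkin–Anh preference (attack anti to the tertiary-alkyl C2′) and the 1,3-anti polar effect of the oxolane oxygen reinforce each other to set C5, while the enol ether reacts anti to the C7 methyl group to set C6 trans, a centre that in any case sits in its thermodynamic arrangement next to the C10 ketone.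

Step 10
Reactants: 13 aldol adduct
Product: 14 C5 TBS ether ketone
Conditions: TBSOTf, 2,6-lutidine, CH2Cl2, −78 → 0 °C
Reagents that add atoms: tert-butyldimethylsilyl triflate CC(C)(C)[Si](C)(C)OS(=O)(=O)C(F)(F)F
Why: Silyl ether formation with a silyl triflate and a hindered pyridine reaches crowded secondary alcohols and is too mild for retro-aldol cleavage or β-elimination.

Step 11
Reactants: 14 C5 TBS ether ketone
Product: 16 C1,C10 diol, via bis-boron adduct 15 (not isolated)
Conditions: 9-BBN (3 equiv), THF, 0 °C → rt; then NaBO3·4H2O, THF/H2O, rt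
Reagents that add atoms: sodium perborate [Na+].[O-]OB=O; 9-borabicyclo[3.3.1]nonane B1C2CCCC1CCC2 (its boron stays only in 15)
Why: Hydroboration–oxidation with the bulky 9-BBN places boron on the terminal carbon C1, and the excess reagent reduces the C10 ketone, whose carbinol configuration is of no consequence because C10 becomes sp2 in step 16.

Step 12
Reactants: 16 C1,C10 diol
Product: 17 primary iodide
Conditions: I2, PPh3, imidazole, CH2Cl2, 0 °C
Reagents that add atoms: iodine II
Why: Appel-type iodination (PPh3, I2, imidazole) is an SN2 process that takes the unhindered primary alcohol and leaves the crowded secondary C10 carbinol.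

Step 13
Reactants: 17 primary iodide
Product: 18 iodo mesylate
Conditions: MsCl, Et3N, CH2Cl2, −10 °C
Reagents that add atoms: methanesulfonyl chloride CS(=O)(=O)Cl
Why: Sulfonate ester formation by way of sulfene reaches the hindered C10 carbinol and turns it into the leaving group for the later E1cB step.

Step 14
Reactants: 18 iodo mesylate
Product: 19 nitro mesylate
Conditions: AgNO2, Et2O, 0 °C → rt, dark
Reagents that add atoms: silver nitrite [Ag+].[O-]N=O
Why: Victor Meyer reaction, in which silver-assisted substitution of a primary iodide by nitrite gives mainly the C-nitro compound under neutral conditions that leave the secondary mesylate, both silyl ethers and the acetate alone.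

Step 15
Reactants: 19 nitro mesylate
Product: 20 C8 alcohol
Conditions: AcOH/THF/H2O (3:1:1), rt
Reagents that add atoms: none
Why: Acid-catalysed silyl ether hydrolysis discriminates by size and crowding, so that the C8 triethylsilyl ether is cleaved while the hindered C5 TBS ether, the mesylate and the tertiary acetate stay.

Step 16
Reactants: 20 C8 alcohol
Product: 22 nitroalkyl cyclopentenone, via mesyloxy ketone 21 (not isolated)
Conditions: DMP, NaHCO3, CH2Cl2, 0 °C → rt; then Et3N, CH2Cl2, 0 °C
Reagents that add atoms: none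
Why: Dess–Martin oxidation gives the β-mesyloxy ketone, which loses methanesulfonate by E1cB elimination on brief contact with Et3N, so that the carbonyl group has moved from C10 to C8, the alkene can only be C9=C10, and the C7 methyl group stays in the more stable trans arrangement.

Step 17
Reactants: 22 nitroalkyl cyclopentenone
Product: 24 trans-fused nitro hydroazulenone, via nitronate anion 23 (not isolated)
Conditions: DBU (0.3 equiv), MeCN (0.005 M), 0 °C → rt; AcOH quench
Reagents that add atoms: none
Why: DBU removes a proton from the C1 nitromethylene group, which is far more acidic than the γ-hydrogen at C6, and the soft nitronate carbon adds to C10, the β-carbon of the C8 enone, after which the C8 enolate is protonated at C9. The closest known reaction type is the intramolecular nitro-Michael addition, routine for five- and six-membered rings and less common for seven-membered ones. The ring C1–C2–C3–C4–C5–C6–C10 closes in the 7-exo-trig mode, with the C9=C10 bond outside the new ring and the branching at C4 and C5 favouring folded chain conformers. C10 is under thermodynamic control, because the addition is reversible under DBU and the fusion should settle with the C10–C1 bond trans to the C6–C5 bond, where both bonds are pseudo-equatorial on the cyclopentanone, while C1 forms as an epimer mixture that disappears when it becomes sp2 in step 20. The step needs 1,4- over 1,2-addition, cyclisation over oligomerisation and nitronate formation over deconjugation of the enone, which are secured in turn by the soft and reversible nucleophile, by the tether on the neighbouring C6 together with high dilution, and by the pKa gap that allows a substoichiometric base at low temperature.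

Step 18
Reactants: 24 trans-fused nitro hydroazulenone
Product: 25 C7=C8 enol triflate
Conditions: Tf2O, 2,6-di-tert-butyl-4-methylpyridine, CH2Cl2, 0 °C → rt
Reagents that add atoms: triflic anhydride O=S(=O)(OS(=O)(=O)C(F)(F)F)C(F)(F)F
Why: Enol triflate formation with Tf2O and a hindered pyridine goes through an O-triflyloxycarbenium ion whose deprotonation favours the more substituted C7=C8 alkene, and the non-basic medium forms no nitronate and allows no retro-Michael reaction.

Step 19
Reactants: 25 C7=C8 enol triflate
Product: 26 nitro hydroazulene with C7=C8 alkene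
Conditions: Pd(OAc)2 (5 mol%), PPh3 (10 mol%), HCO2H, Bu3N, DMF, 60 °C
Reagents that add atoms: none
Why: Palladium-catalysed formate hydrogenolysis of an enol triflate (oxidative addition to zerovalent palladium, decarboxylation of the formate ligand, reductive elimination) replaces OTf by H without moving the C7=C8 alkene, and an aliphatic nitro group is not reduced by this homogeneous system.

Step 20
Reactants: 26 nitro hydroazulene with C7=C8 alkene
Product: 28 C1 ketone, via nitronate anion 27 (not isolated)
Conditions: NaOMe (1.05 equiv), MeOH, 0 °C; then aq. TiCl3, NH4OAc, THF/H2O (pH 5–6), rt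
Reagents that add atoms: water O
Why: Nef reaction in its reductive form, in which trivalent titanium reduces the nitronate by way of the oxime to the imine that is hydrolysed at pH 5–6, conditions that spare the alkene, the TBS ether and the acetate, and C10, now α to the C1 ketone, can be equilibrated once more to the trans fusion if needed.

Step 21
Reactants: 28 C1 ketone
Product: 29 C1 methylene TBS ether
Conditions: Zn, CH2Br2, TiCl4, THF/CH2Cl2, 0 °C → rt
Reagents that add atoms: dibromomethane BrCBr
Why: Takai–Lombardo methylenation uses a non-basic gem-dimetallic reagent that attacks ketones but not esters and should not epimerise C10.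

Step 22
Reactants: 29 C1 methylene TBS ether
Product: 30 target CNP0302132.4
Conditions: HF·pyridine, pyridine, THF, 0 °C → rt
Reagents that add atoms: none
Why: Fluoride-mediated desilylation driven by the strong Si–F bond, buffered with pyridine so that the tertiary acetate and both alkenes are left untouched.

**Compound list**

1 | geraniol, (2E)-3,7-dimethylocta-2,6-dien-1-ol | CC(C)=CCC/C(C)=C/CO | starting material
2 | (2S,3S)-2,3-epoxygeraniol | OC[C@@H]1O[C@@]1(C)CCC=C(C)C | intermediate
3 | allylmagnesium bromide | C=CC[Mg]Br | starting material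
4 | (2R,3S)-2-allyl-3,7-dimethyloct-6-ene-1,3-diol (C5H2OH, C4 R, C2′ S) | OC[C@H]([C@](O)(C)CCC=C(C)C)CC=C | intermediate
5 | (2R,3S)-2-allyl-5-[(2S)-3,3-dimethyloxiran-2-yl]-3-methylpentane-1,3-diol | OC[C@H]([C@](O)(C)CC[C@@H]1OC1(C)C)CC=C | intermediate (not isolated)
6 | 2-{(2R,5S)-5-[(2R)-1-hydroxypent-4-en-2-yl]-5-methyloxolan-2-yl}propan-2-ol (C4 branch and hydroxyisopropyl group cis on the oxolane) | OC[C@H]([C@]1(C)CC[C@H](C(C)(C)O)O1)CC=C | intermediate
7 | diacetate of 6 (primary C5 acetate and tertiary acetate) | CC(=O)OC[C@H]([C@]1(C)CC[C@H](C(C)(C)OC(C)=O)O1)CC=C | intermediate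
8 | 2-{(2R,5S)-5-[(2R)-1-hydroxypent-4-en-2-yl]-5-methyloxolan-2-yl}propan-2-yl acetate | OC[C@H]([C@]1(C)CC[C@H](C(C)(C)OC(C)=O)O1)CC=C | intermediate
9 | (2S)-2-[(2S,5R)-5-(2-acetoxypropan-2-yl)-2-methyloxolan-2-yl]pent-4-enal (same spatial arrangement at C4 as in 8) | O=C[C@H]([C@]1(C)CC[C@H](C(C)(C)OC(C)=O)O1)CC=C | intermediate
10 | (R)-4-hydroxycyclopent-2-en-1-one | O=C1C=C[C@H](O)C1 | starting material
11 | (R)-4-(triethylsilyloxy)cyclopent-2-en-1-one | O=C1C=C[C@H](O[Si](CC)(CC)CC)C1 | intermediate
12 | (3R,4R)-3-methyl-4-(triethylsilyloxy)-1-(trimethylsilyloxy)cyclopent-1-ene (C7 methyl α, C8 oxygen β) | C[Si](C)(C)OC1=C[C@@H](C)[C@H](O[Si](CC)(CC)CC)C1 | intermediate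
13 | aldol adduct: cyclopentanone with C10=O, C6 side chain β, C7 methyl α, C8 OSiEt3 β; free C5 hydroxyl with C5 configured as in the target; allyl on C4; C4, C2′, C5′ as in 9 | O=C1C[C@@H](O[Si](CC)(CC)CC)[C@H](C)[C@H]1[C@H](O)[C@H]([C@]2(C)CC[C@H](C(C)(C)OC(C)=O)O2)CC=C | intermediate
14 | C5 tert-butyldimethylsilyl ether of 13 | O=C1C[C@@H](O[Si](CC)(CC)CC)[C@H](C)[C@H]1[C@H](O[Si](C)(C)C(C)(C)C)[C@H]([C@]2(C)CC[C@H](C(C)(C)OC(C)=O)O2)CC=C | intermediate
15 | bis-boron adduct of 14: C1–B(9-BBN) alkylborane and C10–O–B(9-BBN) borinate | B1(OC2C[C@@H](O[Si](CC)(CC)CC)[C@H](C)[C@H]2[C@H](O[Si](C)(C)C(C)(C)C)[C@H]([C@]3(C)CC[C@H](C(C)(C)OC(C)=O)O3)CCCB4C5CCCC4CCC5)C6CCCC1CCC6 | intermediate (not isolated)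
16 | diol: primary C1 hydroxyl and secondary C10 hydroxyl (C10 epimers), otherwise as 14 | OC1C[C@@H](O[Si](CC)(CC)CC)[C@H](C)[C@H]1[C@H](O[Si](C)(C)C(C)(C)C)[C@H]([C@]2(C)CC[C@H](C(C)(C)OC(C)=O)O2)CCCO | intermediate
17 | C1 iodide of 16 with free C10 hydroxyl | OC1C[C@@H](O[Si](CC)(CC)CC)[C@H](C)[C@H]1[C@H](O[Si](C)(C)C(C)(C)C)[C@H]([C@]2(C)CC[C@H](C(C)(C)OC(C)=O)O2)CCCI | intermediate
18 | C10 methanesulfonate of 17 | CS(=O)(=O)OC1C[C@@H](O[Si](CC)(CC)CC)[C@H](C)[C@H]1[C@H](O[Si](C)(C)C(C)(C)C)[C@H]([C@]2(C)CC[C@H](C(C)(C)OC(C)=O)O2)CCCI | intermediate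
19 | C1 nitro compound with C10 mesylate and C8 OSiEt3 | CS(=O)(=O)OC1C[C@@H](O[Si](CC)(CC)CC)[C@H](C)[C@H]1[C@H](O[Si](C)(C)C(C)(C)C)[C@H]([C@]2(C)CC[C@H](C(C)(C)OC(C)=O)O2)CCC[N+](=O)[O-] | intermediate
20 | C8 alcohol (β) with C10 mesylate, C5 OTBS and C1 nitro group | CS(=O)(=O)OC1C[C@@H](O)[C@H](C)[C@H]1[C@H](O[Si](C)(C)C(C)(C)C)[C@H]([C@]2(C)CC[C@H](C(C)(C)OC(C)=O)O2)CCC[N+](=O)[O-] | intermediate
21 | C8 ketone with β-mesyloxy group on C10 | CS(=O)(=O)OC1CC(=O)[C@H](C)[C@H]1[C@H](O[Si](C)(C)C(C)(C)C)[C@H]([C@]2(C)CC[C@H](C(C)(C)OC(C)=O)O2)CCC[N+](=O)[O-] | intermediate (not isolated)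
22 | key-step precursor: 4,5-trans-disubstituted cyclopent-2-enone (C8=O, C9=C10, C7 methyl α, C6 chain β) with C5 OTBS, oxolane and 3-nitropropyl group on C4 | O=C1C=C[C@H]([C@H](O[Si](C)(C)C(C)(C)C)[C@H]([C@]3(C)CC[C@H](C(C)(C)OC(C)=O)O3)CCC[N+](=O)[O-])[C@H]1C | intermediate
23 | C1 nitronate anion of 22 (counter-ion protonated DBU) | O=C1C=C[C@H]([C@H](O[Si](C)(C)C(C)(C)C)[C@H]([C@]3(C)CC[C@H](C(C)(C)OC(C)=O)O3)CCC=[N+]([O-])[O-])[C@H]1C | intermediate (not isolated)
24 | key-step product: trans-fused nitro hydroazulenone (H6 α, H10 β, C8=O, C7 methyl α, both C1 epimers) | O=[N+]([O-])C1CC[C@@H]([C@]3(C)CC[C@H](C(C)(C)OC(C)=O)O3)[C@@H](O[Si](C)(C)C(C)(C)C)[C@@H]2[C@@H](C)C(=O)C[C@@H]12 | intermediate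
25 | C7=C8 enol triflate of 24 | O=[N+]([O-])C1CC[C@@H]([C@]3(C)CC[C@H](C(C)(C)OC(C)=O)O3)[C@@H](O[Si](C)(C)C(C)(C)C)[C@@H]2C(C)=C(OS(=O)(=O)C(F)(F)F)C[C@@H]12 | intermediate
26 | C1 nitro hydroazulene with C7=C8 alkene | O=[N+]([O-])C1CC[C@@H]([C@]3(C)CC[C@H](C(C)(C)OC(C)=O)O3)[C@@H](O[Si](C)(C)C(C)(C)C)[C@@H]2C(C)=CC[C@@H]12 | intermediate
27 | C1 nitronate anion of 26 (counter-ion sodium) | [O-][N+]([O-])=C1CC[C@@H]([C@]3(C)CC[C@H](C(C)(C)OC(C)=O)O3)[C@@H](O[Si](C)(C)C(C)(C)C)[C@@H]2C(C)=CC[C@@H]12 | intermediate (not isolated)
28 | trans-fused C1 ketone | O=C1CC[C@@H]([C@]3(C)CC[C@H](C(C)(C)OC(C)=O)O3)[C@@H](O[Si](C)(C)C(C)(C)C)[C@@H]2C(C)=CC[C@@H]12 | intermediate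
29 | C5 TBS ether of the target | C=C1CC[C@@H]([C@]3(C)CC[C@H](C(C)(C)OC(C)=O)O3)[C@@H](O[Si](C)(C)C(C)(C)C)[C@@H]2C(C)=CC[C@@H]12 | intermediate
30 | CNP0302132.4 (C4 R, C5 S, C6 S, C10 R, C2′ S, C5′ R) | C=C1CC[C@@H]([C@]2(C)CC[C@H](C(C)(C)OC(C)=O)O2)[C@@H](O)[C@@H]2C(C)=CC[C@@H]12 | target

**Step count**

Total step count: 22. Longest linear sequence: 20 (steps 1–6 and 9–22).

**Steps most likely to fail**

1. Step 17.
- What may go wrong: the closure may stall, because the equilibrium for a seven-membered ring is only weakly favourable. Long contact with the amidine may then move the enone double bond into the tetrasubstituted C6=C7 position, expel silanol from C5 in a vinylogous elimination, or allow intermolecular addition.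
- Fallback (sets out from 22, comes back at 24): the base-mediated equilibrium is replaced by a preformed neutral nucleophile and an irreversible silyl transfer. TMSCl/Et3N in MeCN converts 22 into the trimethylsilyl nitronate F1. A catalytic amount of Bu4NF in THF at −78 °C under high dilution then starts a fluoride-catalysed conjugate addition of the silyl nitronate. In it the silyl group passes to the C8 enolate oxygen and locks the ring as the trimethylsilyl enol ether F2. Citric acid in MeOH hydrolyses F2 to 24. A cis fusion, if formed, would still be open to equilibration at ketone 28.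

2. Step 9.
- What may go wrong: crowding at both reacting carbons may slow the addition. An intrinsic syn/anti preference of the cyclopentenyl silyl ether may also compete with the Felkin–Anh face of the aldehyde and erode selectivity at C5.
- Fallback (sets out from 11 and 9, comes back at 14): C6 is made an sp2 nucleophile, so that only the aldehyde face counts. I2/pyridine in CH2Cl2 converts 11 into (R)-2-iodo-4-(triethylsilyloxy)cyclopent-2-en-1-one F3. A Nozaki–Hiyama–Kishi coupling (CrCl2, catalytic NiCl2, DMF) of F3 with 9 gives the α-(1-hydroxyalkyl)cyclopentenone F4, and TBSOTf/2,6-lutidine gives its silyl ether F5. Conjugate addition of MeMgBr/CuBr·SMe2 anti to the C8 silyloxy group, followed by protonation of the enolate to the 2,3-trans ketone, leads to 14.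

3. Step 18.
- What may go wrong: deprotonation of the triflyloxycarbenium ion may turn toward C9 because C7 is crowded by the C6 substituent. The long exposure to Tf2O may also ionise the tertiary acetate.
- Fallback (sets out from 24, comes back at 26): the alkene is made by reduction and anti elimination instead of by way of an enol derivative. LiBH(s-Bu)3 (2.2 equiv, THF, −78 °C) attacks the C8 ketone from the face opposite to the C7 methyl group and gives the C8 α-carbinol F6, with the hydroxyl cis to the methyl group. MsCl/Et3N gives the mesylate F7. DBU in toluene at 80 °C effects an E2 elimination that uses the antiperiplanar C7–H and follows the Zaitsev orientation to give 26.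

Further compounds
F1 | step 17 | trimethylsilyl nitronate of 22 | O=C1C=C[C@H]([C@H](O[Si](C)(C)C(C)(C)C)[C@H]([C@]3(C)CC[C@H](C(C)(C)OC(C)=O)O3)CCC=[N+]([O-])O[Si](C)(C)C)[C@H]1C
F2 | step 17 | C8 trimethylsilyl enol ether (C8=C9) of 24 | O=[N+]([O-])C1CC[C@@H]([C@]3(C)CC[C@H](C(C)(C)OC(C)=O)O3)[C@@H](O[Si](C)(C)C(C)(C)C)[C@@H]2[C@@H](C)C(O[Si](C)(C)C)=C[C@@H]12
F3 | step 9 | (R)-2-iodo-4-(triethylsilyloxy)cyclopent-2-en-1-one | O=C1C(I)=C[C@H](O[Si](CC)(CC)CC)C1
F4 | step 9 | α-(1-hydroxyalkyl)cyclopentenone (C10=O, C6=C7, C8 OSiEt3 β, free C5 hydroxyl) | O=C1C[C@@H](O[Si](CC)(CC)CC)C=C1[C@H](O)[C@H]([C@]2(C)CC[C@H](C(C)(C)OC(C)=O)O2)CC=C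
F5 | step 9 | C5 tert-butyldimethylsilyl ether of F4 | O=C1C[C@@H](O[Si](CC)(CC)CC)C=C1[C@H](O[Si](C)(C)C(C)(C)C)[C@H]([C@]2(C)CC[C@H](C(C)(C)OC(C)=O)O2)CC=C
F6 | step 18 | C8 α-carbinol of 24 (hydroxyl cis to the C7 methyl group) | O=[N+]([O-])C1CC[C@@H]([C@]3(C)CC[C@H](C(C)(C)OC(C)=O)O3)[C@@H](O[Si](C)(C)C(C)(C)C)[C@@H]2[C@@H](C)[C@@H](O)C[C@@H]12
F7 | step 18 | C8 methanesulfonate of F6 | O=[N+]([O-])C1CC[C@@H]([C@]3(C)CC[C@H](C(C)(C)OC(C)=O)O3)[C@@H](O[Si](C)(C)C(C)(C)C)[C@@H]2[C@@H](C)[C@@H](OS(C)(=O)=O)C[C@@H]12
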